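All runs were generated by integration for an exercise; the scatter is artificial.

The midnight run holds 27.3% of its charge in chains at 30.0 min, with its solid monomer reading 0.8%, which is within the scatter of zero. Chain growth there can therefore be counted in turnovers: the turnover count is the natural logarithm of one over the fraction of the charge not in chains, and midnight's last reading gives 0.319.

all flasks: radical scavenger 0.05 mol%

|  | solid monomer | initiator | remark | time |
|---|---|---|---|---|
| spring | 2.2 M | 2.5 mol% | run made earlier |  |
| midnight | 0.75 M | 2.5 mol% | run made earlier |  |
| south-east | 1.5 M | 2.5 mol% |  | 2.5 h |
| south | 1.5 M | 5 mol% |  | 2.5 h |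

| run | time / min | monomer in chains / % | solid monomer / % |
|---|---|---|---|
| spring | 8.00 | 8.3 | 50.3 |
| spring | 15.0 | 18.1 | 21.6 |
| spring | 25.0 | 24.9 | 1.4 |
| spring | 30.0 | 27.4 | 1.4 |
| midnight | 8.00 | 14.6 | 0 |
| midnight | 15.0 | 21.5 | 0.5 |
| midnight | 25.0 | 25.2 | 0.3 |
| midnight | 30.0 | 27.3 | 0.8 |

(readings scatter by 1 percentage point)

- which of the two ends with the higher amount of monomer in chains, in percent of the solid monomer charged ("neither" if they lie within 2 percentage points) (south-east / south / neither)
- monomer in chains at the end, in percent of the solid monomer charged, south-east
- monomer in chains at the end, in percent of the solid monomer charged, south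

- solid, in amounts per volume of the solution: solid monomer
- the numbers in the tables scatter by 1 percentage point (one standard deviation)
- at the start none of the solid monomer is in solution

If growing radicals end each other in pairs, the count on the plateau should go with the square root of the initiator per volume. At equal solid monomer, the turnover factor, the square root of the ratio of two initiator loadings, multiplies one flask's count to give the other's. For south against south-east, it is 1.41.

My own reckoning takes midnight's count as its plateau. South-east carries 2.00 times midnight's initiator per volume, so its count is 0.451, which puts 36.3% in chains. Turning the question round, on this reckoning south leads by less than the margin if its count stands below 1.07 times south-east's. The turnover factor stands well above that, so south should lead, with 47.1% by my reckoning.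

The forecast names south, with 35% (30% to 41%) for south-east and 45% (38% to 53%) for south, slightly below my figures. One of its grounds is this: “Once dissolved, spring's rate per free monomer is about 1.8 times midnight's”.

South-east ends at 32.6% and south at 42.6%, so south leads, as the forecast said.

    solid monomer ⇌ free monomer, rate k1*(cs1 - [free monomer]) while solid is left; crystals form when [free monomer] > cs1 (solubility = 0.620 M, k = 0.0133 s⁻¹)
    free monomer + growing radical → monomer in chains + growing radical, rate k2*[growing radical]*[free monomer] (k = 253 M⁻¹ s⁻¹)
    initiator → 2 initiating radical (k = 5.85 × 10⁻⁴ s⁻¹)
    growing radical + radical scavenger → ended chains (k = 7.19 × 10⁶ M⁻¹ s⁻¹)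
    2 growing radical → dead chain (k = 2.50 × 10⁶ M⁻¹ s⁻¹)
    free monomer + initiating radical → growing radical + monomer in chains (k = 17100 M⁻¹ s⁻¹)
    2 free monomer → homo dimer (k = 0.00200 M⁻¹ s⁻¹)

The higher initiator loading is the main reason for the gap: with south-east's loading, south holds 32.6% instead of 42.6%. South-east's count of 0.394, multiplied by the turnover factor, gives 42.6%, against the 42.6% that south holds. A neighbour of south-east with 4.2 mol% of initiator has a turnover factor of 1.30, which gives 40.1%, and that flask holds 40.0% in chains.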